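At early times the green run already showed how fast starting material went. With 0.45 M of reagent, 71.9% of the starting material was left after 10.0 min. I began with one step, starting material + reagent → target, with rate k·[starting material]·[reagent]. That first reading gave k = 0.0801 /M/min, and the reading at 60.0 min gave 0.0807 /M/min.

| setting | green | flask |
|---|---|---|
| starting material | 0.25 M | 0.50 M |
| reagent | 0.45 M | 0.450 M |
| initiator | 50 mM | 50 mM |
| remark | run made earlier |  |
| time |  | 6.0 h |

green run (percent of the starting material charged)

| time / min | target / % | starting material / % |
|---|---|---|
| 10.0 | 28.0 | 71.9 |
| 20.0 | 44.8 | 54.4 |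
| 30.0 | 57.9 | 40.7 |
| 40.0 | 65.8 | 33.2 |
| 50.0 | 72.5 | 26.6 |
| 60.0 | 77.7 | 21.4 |
| 80.0 | 82.7 | 13.5 |

(each reading ± 0.5 percentage points)



- amount of target in percent of the starting material charged, at 40 min, 2.0 h and 6.0 h

I carried one quantity, τ, the half-time of starting material at a given reagent concentration (a half-time taken as pseudo-first-order):

τ = ln(2)/(k·[reagent]) = 19.2 min at the charged reagent

The new flask has the same reagent charge as the green run, so τ starts the same, but it lengthens as reagent is used. In the new flask reagent is the limiting reagent, so the main step has a ceiling of 90.0%. With charges a and b of starting material and reagent, the target fraction y at time t is: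

E = exp((a − b)·k·t), y = (E − 1)/(E·a/b − 1)

y = 57.1% at 40 min, 77.4% at 2.0 h, 87.3% at 6.0 h

Next I added a slow loss of target. The green balance was short by 0.9 percentage points at 60.0 min and 3.8 points at 80.0 min. I expected that to lower the late values, but one reading gave me no size for it. Last came the initiator: I expected its dying away to lower the late values further, and I read no size for that from the green run. So I held my figures as an upper line.

The forecast stood lower than my line , at 56%, 75% and 84% for the same times, with the remark “so I shade the later values down”.

The flask gave 50.5%, 69.8% and 78.8% at those times.

    reagent + first chain carrier ⇌ target + second chain carrier (K = 0.830, k = 8.00 × 10⁶ /M/h)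
    starting material + second chain carrier → by-product + first chain carrier (k = 3.20 × 10⁶ /M/h)
    target → over-reaction product (k = 0.00620 /h)
    starting material + initiating radical → capped initiator + first chain carrier (k = 7.10 × 10⁶ /M/h)
    2 first chain carrier → ended chains A (k = 6.50 × 10⁶ /M/s)
    2 second chain carrier → ended chains B (k = 3.00 × 10⁶ /M/s)
    initiator → 2 initiating radical (k = 0.0940 /h)

At 6.00 h in the flask, τ taken at the reagent left, 9.6% of its charge, is 3.35 h. Starting material's half-life by its step with the second chain carrier was 7.4 h, about twice as long, and the backward turnover of the target-forming step stood at 78% of the forward one. With every charge halved, τ doubles to 38.4 min, the main step gives 82.2% over 6.0 h, and that thinned flask gave 75.8%.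

The earlier runs and the new flask were generated by integration on assumed constants; scatter was added.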